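**Plan**

1. Numbering follows ent-kaurane: ring A = C1–C5 and C10 (ketone C1, aldehyde C6 on C5); lactone C7(=O)–O–C20–C10–C9–C8; ring C = C8, C9, C11, C12, C13, C14; ring D = C8, C15, C16, C13, C14 with C17 on C16.
2. Retrosynthesis: the C1/C6 oxidation levels and the C15 acetate are adjusted last; C13–C16 is cut (vinyl radical closure of ring D); the C7–O–C20 lactone is opened and C20 returned to the carbonyl of a ring A γ-lactone (C20–O–C6); C8–C14 is cut by a retro-[3,3] shift that restores a C7–O–C12 lactone; then C8–C15 (alkylation) and C9–C10 (Michael addition) are cut.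
3. Feature used: C8 is quaternary, α to the C7 carboxyl and bonded to C14, with C12 one carbon beyond C13. A C7 ester of a C12 allylic alcohol (vinyl = C13=C14), tied into the ring C7–O–C12–C11–C9–C8, can therefore hand C14 to C8 as a lactone silyl ketene acetal.
4. Forward: ring A first (dienone to keto lactone 7); the temporary δ-lactone 11 is joined through C9–C10; ring C arises in the Ireland–Claisen step; the target lactone by reduction and lactonisation; ring D by radical cyclisation; then C15 and the C1/C6 oxidation levels.
5. Stereochemistry: C5 from rhodium/BINAP conjugate vinylation; C10 from the obligatory cis fusion of the keto lactone; C12 from asymmetric allylboration; C9 by addition anti to the C12 vinyl group; C8 by chirality transfer from C12; C13 by the geometry of bridging; C15 by exo hydride delivery.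

Key step: step 13

Assumption: the sense of induction in steps 2 and 6 is taken to follow the usual behaviour of these reagents ((R)-BINAP giving the 5R adduct, the (−)-allylborane attacking the si face of the aldehyde); if either proved opposite, the other enantiomer of ligand or reagent would be used.

**Route**

Step 1
Reactants: 1 4,4-dimethylcyclohex-2-en-1-one
Product: 2 4,4-dimethylcyclohexa-2,5-dien-1-one
Conditions: DDQ, 1,4-dioxane, 100 °C
Reagents that add atoms: none
Why: Quinone dehydrogenation: DDQ takes hydride from C5 of the dienol form of the enone and loss of the C6 proton gives the cross-conjugated dienone, a standard way to 4,4-disubstituted cyclohexadienones that creates no stereocentre.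

Step 2
Reactants: 2 4,4-dimethylcyclohexa-2,5-dien-1-one
Product: 3 (5R)-5-ethenyl-4,4-dimethylcyclohex-2-en-1-one
Conditions: CH2=CHBF3K, [Rh(cod)2]BF4 (3 mol %), (R)-BINAP (3.3 mol %), toluene/H2O, 80 °C
Reagents that add atoms: potassium vinyltrifluoroborate, C=C[B-](F)(F)F.[K+]
Why: Rhodium-catalysed asymmetric conjugate addition of an alkenylboron reagent (Hayashi–Miyaura reaction) desymmetrises the dienone, the BINAP-bound vinylrhodium species adding to one of the two enantiotopic faces of a β-carbon so that C5 is set as R by the ligand, as known for alkenyl transfer to 4,4-disubstituted cyclohexadienones.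

Step 3
Reactants: 3 (5R)-5-ethenyl-4,4-dimethylcyclohex-2-en-1-one
Product: 5 (5S)-5-(hydroxymethyl)-4,4-dimethylcyclohex-2-en-1-one, via keto aldehyde 4 (not isolated)
Conditions: O3, CH2Cl2/MeOH, −78 °C (Sudan Red 7B end point); Me2S; then NaBH4, −78 to −40 °C
Reagents that add atoms: ozone, [O-][O+]=O
Why: Ozonolysis then hydride reduction: the isolated vinyl group is cleaved far faster than the electron-poor enone double bond, and the aldehyde 4 is reduced in the same flask at low temperature ahead of the conjugated ketone, which also prevents epimerisation at C5 next to the formyl group.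

Step 4
Reactants: 5 (5S)-5-(hydroxymethyl)-4,4-dimethylcyclohex-2-en-1-one
Product: 6 methyl [(1S)-6,6-dimethyl-3-oxocyclohex-4-en-1-yl]methyl carbonate
Conditions: ClCO2Me, pyridine, CH2Cl2, 0 °C
Reagents that add atoms: methyl chloroformate, COC(Cl)=O
Why: Acylation of the primary alcohol by a chloroformate with pyridine as base gives the mixed carbonate that carries the future C20 carbon.

Step 5
Reactants: 6 methyl [(1S)-6,6-dimethyl-3-oxocyclohex-4-en-1-yl]methyl carbonate
Product: 7 (3aS,7aR)-4,4-dimethyl-3a,4-dihydro-2-benzofuran-1,7(3H,7aH)-dione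
Conditions: LiN(SiMe3)2 (2.2 equiv), THF, −78 to 0 °C; aq. HCl
Reagents that add atoms: none
Why: Intramolecular Claisen (Dieckmann-type) C-acylation: the only enolisable position is C10 (C2 is vinylic), its cross-conjugated dienolate attacks the carbonate carbonyl in a 5-exo-trig closure with loss of methoxide, and because a five-membered lactone on a six-membered ring can only be cis-fused, C10 is set relative to C5 with C20 and C6 on the same face.

Step 6
Reactants: 8 acrolein
Product: 9 (3S)-hexa-1,5-dien-3-ol
Conditions: (−)-Ipc2B(allyl), Et2O, −78 °C; then NaOH, H2O2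
Reagents that add atoms: (−)-B-allyldiisopinocampheylborane, C=CCB([C@@H]1C[C@@H]2C[C@H]([C@H]1C)C2(C)C)[C@@H]1C[C@@H]2C[C@H]([C@H]1C)C2(C)C
Why: Brown allylboration: the allyl group is delivered through a chair-like six-membered transition state in which the isopinocampheyl groups of the (−)-reagent direct attack to the si face of the aldehyde, setting the carbinol carbon C12 as S.

Step 7
Reactants: 9 (3S)-hexa-1,5-dien-3-ol
Product: 10 (3S)-hexa-1,5-dien-3-yl prop-2-enoate
Conditions: CH2=CHCOCl, Et3N, CH2Cl2, 0 °C
Reagents that add atoms: acryloyl chloride, C=CC(Cl)=O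
Why: Esterification of the secondary alcohol with an acid chloride and amine base, which leaves the C12 centre untouched.

Step 8
Reactants: 10 (3S)-hexa-1,5-dien-3-yl prop-2-enoate
Product: 11 (6S)-6-ethenyl-5,6-dihydro-2H-pyran-2-one
Conditions: second-generation Grubbs catalyst RuCl2(=CHPh)(PCy3)(H2IMes) (2 mol %), CH2Cl2 (0.005 M), 40 °C
Reagents that add atoms: none
Why: Ring-closing metathesis: the ruthenium carbene loads on the unhindered allyl terminus and closes onto the acrylate to the six-membered unsaturated lactone with loss of ethene, the vinyl group on the oxygen-bearing carbon being too hindered and deactivated to compete.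

Step 9
Reactants: 7 (3aS,7aR)-4,4-dimethyl-3a,4-dihydro-2-benzofuran-1,7(3H,7aH)-dione; 11 (6S)-6-ethenyl-5,6-dihydro-2H-pyran-2-one
Product: 12 Michael adduct (keto bis-lactone; C9 trans to the C12 vinyl group on the δ-lactone; C9 on C10 cis to H-5)
Conditions: Cs2CO3 (0.1 equiv), MeCN, 0 °C to rt
Reagents that add atoms: none
Why: Base-catalysed Michael addition of a 1,3-dicarbonyl compound to an unsaturated lactone: the enolate of 7 attacks C9 axially on the face anti to the C12 vinyl group, which sets C9 (4,6-trans lactone), while at the nucleophile the new bond can form only cis to H-5 because the γ-lactone must remain cis-fused, which sets C10 with C9 trans to C6; tying C6 and C20 back in the lactone keeps the tertiary nucleophile compact and acidic enough for a weak base that does not open the vinyl lactone, and 7 itself protonates the transient C8 enolate.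

Step 10
Reactants: 12 Michael adduct (keto bis-lactone)
Product: 13 C1 allylic alcohol (1-OH cis to C20)
Conditions: NaBH4, CeCl3·7H2O, MeOH, −78 °C
Reagents that add atoms: none
Why: Luche reduction: cerium-assisted 1,2-hydride addition to the ring A enone, expected anti to the axial C20 carbon on C10 so that the C1 hydroxyl is cis to C20, removes the ketone that would allow retro-Michael cleavage of the C9–C10 bond and conjugate attack on C3 in the enolate steps to come; the C1 configuration is immaterial because C1 is re-oxidised in step 22.

Step 11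
Reactants: 13 C1 allylic alcohol
Product: 14 C1 tert-butyldimethylsilyl ether
Conditions: t-BuMe2SiOTf, 2,6-lutidine, CH2Cl2, −78 to 0 °C
Reagents that add atoms: tert-butyldimethylsilyl trifluoromethanesulfonate, CC(C)(C)[Si](C)(C)OS(=O)(=O)C(F)(F)F
Why: Silylation of a hindered secondary alcohol with a silyl triflate and a hindered pyridine base, done at once so that the C1 hydroxyl cannot attack the δ-lactone carbonyl.

Step 12
Reactants: 14 C1 tert-butyldimethylsilyl ether
Product: 15 C8 (2-bromoprop-2-enyl) δ-lactone (side chain trans to ring A; vinyl at C12 trans to ring A)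
Conditions: LiN(i-Pr)2, THF, −78 °C; CH2=C(Br)CH2Br, DMPU, −78 to −40 °C
Reagents that add atoms: 2,3-dibromopropene, C=C(Br)CBr
Why: Lactone enolate alkylation: C8 is the only enolisable carbon (C10 is quaternary) and the allylic bromide enters trans to the bulky ring A substituent on C9, a centre that is erased again in step 13.

Step 13
Reactants: 15 C8 (2-bromoprop-2-enyl) δ-lactone
Product: 18 ring C cyclohex-3-ene-1-carboxylic acid (C8 quaternary; C7 cis to C10; C12=C13 alkene), via silyl ketene acetal 16 (not isolated), via trimethylsilyl ester 17 (not isolated)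
Conditions: LiN(i-Pr)2, Me3SiCl, THF/DMPU, −78 °C; then toluene, 105 °C; 1 M HCl, THF
Reagents that add atoms: none
Why: Ireland–Claisen rearrangement of a lactone silyl ketene acetal: deprotonation at C8 and O-silylation give the endocyclic ketene acetal 16, which erases the C8 centre of 15, and on heating the array C8=C7–O–C12–C13=C14 undergoes a concerted suprafacial [3,3]-sigmatropic shift in which C14 bonds to C8 while the O–C12 bond breaks, giving silyl ester 17 and, after hydrolysis, acid 18. The closest known reaction type is the Claisen rearrangement of silyl ketene acetals of 6-alkenyl δ-lactones to cyclohex-3-enecarboxylic acids. Ring C (C8, C9, C11, C12, C13, C14) closes as a six-membered carbocycle within the [3,3] shift, and because C8 and C12 are also linked through C9–C11 the transition state is necessarily boat-like, the ring oxygen being expelled into the carboxyl group. The new quaternary stereocentre C8 is controlled by C12: the vinyl group can reach only the face of the ketene acetal on which it stands, so its configuration is transferred to C8 as C12 itself becomes part of the C12=C13 alkene. The step needs C14 to reach C8 on the face opposite ring A, and this is secured by the 4,6-trans relation of the C9 and C12 substituents set in step 9, which lets ring A sit equatorial while the vinyl group is axial over the ketene acetal; the result is C7 cis to C10 and the bromoallyl arm cis to H-9 on ring C. The ring A γ-lactone is untouched because its α-carbon C10 is quaternary, and the vinyl bromide should survive the brief exposure to the amide base at low temperature.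

Step 14
Reactants: 18 ring C cyclohex-3-ene-1-carboxylic acid
Product: 20 7,20-lactone alcohol (free C6 hydroxyl), via dihydroxy acid 19 (not isolated)
Conditions: LiBHEt3 (4 equiv), THF, 0 °C; aq. HCl; then TsOH·H2O (cat.), CH2Cl2, rt
Reagents that add atoms: none
Why: Chemoselective hydride reduction then lactonisation: the triethylborohydride only deprotonates the carboxylic acid, whose carboxylate is not reduced, while it reduces the ring A γ-lactone to the C20 and C6 primary alcohols, and on acid treatment the C7 acid closes onto the C20 hydroxyl in a six-membered lactonisation helped by the quaternary carbons C8 and C10 and preferred over the seven-membered closure through the C6 hydroxyl.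

Step 15
Reactants: 20 7,20-lactone alcohol
Product: 21 1,6-bis(tert-butyldimethylsilyl) ether
Conditions: t-BuMe2SiCl, imidazole, DMF, rt
Reagents that add atoms: tert-butyldimethylsilyl chloride, CC(C)(C)[Si](C)(C)Cl
Why: Imidazole-promoted silylation of the remaining primary alcohol, so that C6 is protected during the oxidation and reduction at C15.

Step 16
Reactants: 21 1,6-bis(tert-butyldimethylsilyl) ether
Product: 22 tetracyclic 16(17)-ene (ring D closed; C15 methylene)
Conditions: Bu3SnH, AIBN (cat.), benzene (0.02 M), 80 °C
Reagents that add atoms: none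
Why: Tin hydride-mediated vinyl radical cyclisation: bromine abstraction gives the C16 vinyl radical, which closes 5-exo-trig onto C13 of the ring C alkene to form ring D, C13 being fixed because the two-atom bridge can span only the face of ring C that carries C15, and the C12 radical is then reduced by the stannane, kept concentrated enough to outrun homoallyl rearrangement to a bicyclo[2.2.2]octane.

Step 17
Reactants: 22 tetracyclic 16(17)-ene
Product: 23 15-exo alcohol
Conditions: SeO2 (cat.), t-BuOOH, CH2Cl2, rt
Reagents that add atoms: selenium dioxide, O=[Se]=O; tert-butyl hydroperoxide, CC(C)(C)OO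
Why: Selenium dioxide allylic hydroxylation (ene reaction then [2,3]-sigmatropic shift): of the allylic positions of the 1,1-disubstituted alkene only C15 can react because C13 is a bridgehead, oxygen arrives on the open exo face, a configuration erased in step 18, and the hindered, oxygen-substituted ring A alkene is expected to react far more slowly.

Step 18
Reactants: 23 15-exo alcohol
Product: 24 16(17)-en-15-one
Conditions: Dess–Martin periodinane, CH2Cl2, rt
Reagents that add atoms: none
Why: Dess–Martin oxidation of the secondary allylic alcohol to the α-methylene ketone under non-basic conditions that spare the silyl ethers and the lactone.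

Step 19
Reactants: 24 16(17)-en-15-one
Product: 25 15-endo alcohol (oxygen syn to C9)
Conditions: NaBH4, CeCl3·7H2O, MeOH, −78 °C
Reagents that add atoms: none
Why: Luche reduction: cerium-assisted 1,2-reduction of the α-methylene ketone with hydride entering from the exo face, away from the axial hydrogen on C11 of the three-carbon bridge, gives the endo alcohol with oxygen syn to C9, the C15 configuration of the target.

Step 20
Reactants: 25 15-endo alcohol
Product: 26 15-acetate
Conditions: Ac2O, DMAP (cat.), pyridine, rt
Reagents that add atoms: acetic anhydride, CC(=O)OC(C)=O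
Why: DMAP-catalysed acetylation of the secondary allylic alcohol, which proceeds with retention at C15.

Step 21
Reactants: 26 15-acetate
Product: 27 1,6-diol
Conditions: HF·pyridine, THF, 0 °C to rt
Reagents that add atoms: none
Why: Fluoride-mediated cleavage of both silyl ethers under mildly acidic conditions, which spare the acetate and the lactone and avoid base-induced transfer of the lactone acyl group to the freed C1 hydroxyl.

Step 22
Reactants: 27 1,6-diol
Product: 28 target CNP0108627.4
Conditions: Dess–Martin periodinane, CH2Cl2, rt
Reagents that add atoms: none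
Why: Dess–Martin oxidation of both alcohols, the allylic C1 alcohol giving the ring A enone and the C6 alcohol the aldehyde, under non-basic conditions in which C5, which has no β-hydrogen to lose, should not epimerise.

**Compound list**

1 | 4,4-dimethylcyclohex-2-en-1-one | CC1(C)CCC(=O)C=C1 | starting material
2 | 4,4-dimethylcyclohexa-2,5-dien-1-one | CC1(C)C=CC(=O)C=C1 | intermediate
3 | (5R)-5-ethenyl-4,4-dimethylcyclohex-2-en-1-one | O=C1C=CC(C)(C)[C@@H](C=C)C1 | intermediate
4 | (1S)-6,6-dimethyl-3-oxocyclohex-4-ene-1-carbaldehyde | O=C1C=CC(C)(C)[C@@H](C=O)C1 | intermediate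
5 | (5S)-5-(hydroxymethyl)-4,4-dimethylcyclohex-2-en-1-one | O=C1C=CC(C)(C)[C@@H](CO)C1 | intermediate
6 | methyl [(1S)-6,6-dimethyl-3-oxocyclohex-4-en-1-yl]methyl carbonate | O=C1C=CC(C)(C)[C@@H](COC(=O)OC)C1 | intermediate
7 | (3aS,7aR)-4,4-dimethyl-3a,4-dihydro-2-benzofuran-1,7(3H,7aH)-dione (cis-fused ring A keto lactone; lactone C=O is C20, OCH2 is C6) | O=C1C=CC(C)(C)[C@H]2COC(=O)[C@@H]12 | intermediate
8 | acrolein | C=CC=O | starting material
9 | (3S)-hexa-1,5-dien-3-ol | C=C[C@@H](O)CC=C | intermediate
10 | (3S)-hexa-1,5-dien-3-yl prop-2-enoate | C=C[C@@H](OC(=O)C=C)CC=C | intermediate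
11 | (6S)-6-ethenyl-5,6-dihydro-2H-pyran-2-one | C=C[C@@H]1CC=CC(=O)O1 | intermediate
12 | Michael adduct: 6-vinyl δ-lactone bonded at C9 to C10 of keto lactone 7 (C9 trans to the vinyl group; C9 cis to H-5 on ring A) | C=C[C@@H]1C[C@@H]([C@]23C(=O)C=CC(C)(C)[C@H]2COC3=O)CC(=O)O1 | intermediate
13 | C1 allylic alcohol of 12 (1-OH cis to C20) | C=C[C@@H]1C[C@@H]([C@]23[C@@H](O)C=CC(C)(C)[C@H]2COC3=O)CC(=O)O1 | intermediate
14 | 1-O-tert-butyldimethylsilyl ether of 13 | C=C[C@@H]1C[C@@H]([C@]23[C@@H](O[Si](C)(C)C(C)(C)C)C=CC(C)(C)[C@H]2COC3=O)CC(=O)O1 | intermediate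
15 | 14 carrying a 2-bromoprop-2-enyl group on C8, trans to ring A (precursor of the key step) | C=C[C@@H]1C[C@@H]([C@]23[C@@H](O[Si](C)(C)C(C)(C)C)C=CC(C)(C)[C@H]2COC3=O)[C@H](CC(Br)=C)C(=O)O1 | intermediate
16 | endocyclic trimethylsilyl ketene acetal of 15 (C7=C8) | C=C[C@@H]1C[C@@H]([C@]23[C@@H](O[Si](C)(C)C(C)(C)C)C=CC(C)(C)[C@H]2COC3=O)C(CC(Br)=C)=C(O[Si](C)(C)C)O1 | intermediate
17 | trimethylsilyl ester of 18 | C[Si](C)(C)OC(=O)[C@@]1(CC(Br)=C)CC=CC[C@H]1[C@]23[C@@H](O[Si](C)(C)C(C)(C)C)C=CC(C)(C)[C@H]2COC3=O | intermediate
18 | ring C acid: 1-(2-bromoprop-2-enyl)cyclohex-3-ene-1-carboxylic acid with ring A on C9 (C8 quaternary, C7 cis to C10; product of the key step) | OC(=O)[C@@]1(CC(Br)=C)CC=CC[C@H]1[C@]23[C@@H](O[Si](C)(C)C(C)(C)C)C=CC(C)(C)[C@H]2COC3=O | intermediate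
19 | dihydroxy acid: 18 with the ring A lactone reduced to C20H2OH and C6H2OH | OC(=O)[C@@]1(CC(Br)=C)CC=CC[C@H]1[C@]1(CO)[C@@H](O[Si](C)(C)C(C)(C)C)C=CC(C)(C)[C@H]1CO | intermediate
20 | 7,20-lactone (spiro at C10) with free C6 hydroxyl | C=C(Br)C[C@]12CC=CC[C@H]1[C@]1(COC2=O)[C@@H](O[Si](C)(C)C(C)(C)C)C=CC(C)(C)[C@H]1CO | intermediate
21 | 6-O-tert-butyldimethylsilyl ether of 20 | C=C(Br)C[C@]12CC=CC[C@H]1[C@]1(COC2=O)[C@@H](O[Si](C)(C)C(C)(C)C)C=CC(C)(C)[C@H]1CO[Si](C)(C)C(C)(C)C | intermediate
22 | tetracycle with ring D closed (C13–C16), 16(17)-ene, C15 methylene | C=C1[C@@H]2CC[C@@H]3[C@](C2)(C(=O)OC[C@]32[C@@H](O[Si](C)(C)C(C)(C)C)C=CC(C)(C)[C@H]2CO[Si](C)(C)C(C)(C)C)C1 | intermediate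
23 | 15-exo alcohol (15-epimer of 25) | C=C1[C@@H]2CC[C@@H]3[C@](C2)(C(=O)OC[C@]32[C@@H](O[Si](C)(C)C(C)(C)C)C=CC(C)(C)[C@H]2CO[Si](C)(C)C(C)(C)C)[C@H]1O | intermediate
24 | 16(17)-en-15-one | C=C1[C@@H]2CC[C@@H]3[C@](C2)(C(=O)OC[C@]32[C@@H](O[Si](C)(C)C(C)(C)C)C=CC(C)(C)[C@H]2CO[Si](C)(C)C(C)(C)C)C1=O | intermediate
25 | 15-endo alcohol (oxygen syn to C9) | C=C1[C@@H]2CC[C@@H]3[C@](C2)(C(=O)OC[C@]32[C@@H](O[Si](C)(C)C(C)(C)C)C=CC(C)(C)[C@H]2CO[Si](C)(C)C(C)(C)C)[C@@H]1O | intermediate
26 | 15-acetate of 25 | C=C1[C@@H]2CC[C@@H]3[C@](C2)(C(=O)OC[C@]32[C@@H](O[Si](C)(C)C(C)(C)C)C=CC(C)(C)[C@H]2CO[Si](C)(C)C(C)(C)C)[C@@H]1OC(C)=O | intermediate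
27 | 1,6-diol 15-acetate | C=C1[C@@H]2CC[C@@H]3[C@](C2)(C(=O)OC[C@]32[C@@H](O)C=CC(C)(C)[C@H]2CO)[C@@H]1OC(C)=O | intermediate
28 | CNP0108627.4 (15-acetoxy-1-oxo-7,20-olide 6-aldehyde, 2-ene, 16(17)-ene) | C=C1[C@@H]2CC[C@@H]3[C@](C2)(C(=O)OC[C@]32C(=O)C=CC(C)(C)[C@H]2C=O)[C@@H]1OC(C)=O | target

**Step count and risks**

Total: 22 steps. Longest linear sequence: 19 steps (steps 1–5, then 9–22); the lactone branch (steps 6–8) joins at step 9.

Most likely to fail, in this order:

Step 9. The C–C bond forms at a tertiary carbon next to the gem-dimethyl-bearing C5, so addition may be slow and reverse (retro-Michael), while the base may open the vinyl lactone by γ-deprotonation and elimination. The fallback sets out from 9 and 7 and returns at 12.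
- 9 is silylated (t-BuMe2SiCl, imidazole) to (3S)-3-(tert-butyldimethylsilyloxy)hexa-1,5-diene F1.
- Cross-metathesis of the unhindered allyl terminus of F1 with crotonaldehyde (second-generation Hoveyda–Grubbs catalyst RuCl2(=CH-2-i-PrOC6H4)(H2IMes)) should give (2E,5S)-5-(tert-butyldimethylsilyloxy)hepta-2,6-dienal F2.
- Iminium activation of F2 by a diphenylprolinol trimethylsilyl ether (the enantiomer that exposes the required face of C9) makes the acceptor far more electrophilic than the lactone. It should let 7 add to give the Michael adduct aldehyde F3, with C10 again fixed by the cis ring fusion.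
- HF·pyridine removes the silyl group and the freed C12 hydroxyl closes onto the aldehyde as the lactol F4.
- Oxidation of F4 (TEMPO, PhI(OAc)2) gives 12.

Step 13. Enolisation at the crowded C8–H may be incomplete, and the ketene acetal may decompose (C-silylation, fragmentation) before it rearranges, because the reactive boat suffers allylic strain between the C8 arm and ring A. The fallback sets out from 14 and returns at 18.
- The same enolisation, silylation and heating applied to 14 should give the C8-unsubstituted silyl ketene acetal F5, which has no such strain.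
- F5 should rearrange, with C14 still delivered from the vinyl face, to the trimethylsilyl ester F6, and hydrolysis gives the ring C acid with C8–H F7.
- The dianion of F7 (LiN(i-Pr)2, 2 equiv, THF/DMPU) is alkylated with 2,3-dibromopropene on the face of ring C away from ring A. This places the bromoallyl arm cis to H-9 and gives 18, the quaternary centre now being set by alkylation of a ring C enolate.

Step 2. Facial discrimination at the crowded β-carbon may be poor, the vinylboron reagent may be lost by protodeboronation, or a second vinyl group may add to the product enone. The fallback sets out from 2 and returns at 5 through 4.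
- Conjugate addition of nitromethane to 2 under iminium catalysis by a 9-amino-9-deoxy-epi-cinchona primary amine with an acid co-catalyst (pseudo-enantiomer chosen for the 5S adduct) should give (5S)-4,4-dimethyl-5-(nitromethyl)cyclohex-2-en-1-one F8.
- A Nef reaction (NaOMe, then cold aqueous H2SO4) converts the nitromethyl group into the aldehyde 4, which is reduced at once with NaBH4 to 5 as in step 3.

Further compounds
F1 | step 9 | (3S)-3-(tert-butyldimethylsilyloxy)hexa-1,5-diene | C=C[C@@H](O[Si](C)(C)C(C)(C)C)CC=C
F2 | step 9 | (2E,5S)-5-(tert-butyldimethylsilyloxy)hepta-2,6-dienal | C=C[C@@H](O[Si](C)(C)C(C)(C)C)C/C=C/C=O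
F3 | step 9 | Michael adduct aldehyde (C9 bonded to C10 of 7; C12 silyl ether) | O=CC[C@@H](C[C@H](O[Si](C)(C)C(C)(C)C)C=C)[C@]23C(=O)C=CC(C)(C)[C@H]2COC3=O
F4 | step 9 | lactol of 12 (C7 hemiacetal, anomers) | C=C[C@@H]1C[C@@H]([C@]23C(=O)C=CC(C)(C)[C@H]2COC3=O)CC(O)O1
F5 | step 13 | trimethylsilyl ketene acetal of 14 (C8 unsubstituted) | C=C[C@@H]1C[C@@H]([C@]23[C@@H](O[Si](C)(C)C(C)(C)C)C=CC(C)(C)[C@H]2COC3=O)C=C(O[Si](C)(C)C)O1
F6 | step 13 | trimethylsilyl ester of F7 | C[Si](C)(C)OC(=O)[C@H]1CC=CC[C@H]1[C@]23[C@@H](O[Si](C)(C)C(C)(C)C)C=CC(C)(C)[C@H]2COC3=O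
F7 | step 13 | ring C acid with C8–H (cyclohex-3-ene-1-carboxylic acid with ring A on C9, C7 cis to C10) | OC(=O)[C@H]1CC=CC[C@H]1[C@]23[C@@H](O[Si](C)(C)C(C)(C)C)C=CC(C)(C)[C@H]2COC3=O
F8 | step 2 | (5S)-4,4-dimethyl-5-(nitromethyl)cyclohex-2-en-1-one | O=C1C=CC(C)(C)[C@@H](C[N+](=O)[O-])C1
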